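**Assumption (one line):** each half is numbered as a quinolizidin-2-one (N5; C1 and C9 carry the pentamethylene chains); read from the SMILES, the half written first ("half A") is (1S,3R,9R,9aR) and cis-fused, the other ("half B") is (1S,3R,9S,9aS), trans-fused and all-equatorial.

**Note on stereocontrol:** this route does not set the stereocentres selectively. All eight centres are epimerisable, so relative configuration is taken from a thermodynamic pool (step 6) and absolute configuration from a resolution (step 7). The share of the wanted unsymmetrical isomer in that pool is not known in advance.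

## Retrosynthetic overview

1. 17 ⇐ enantiomer separation of racemate 16, taken from the equilibrating pool of 16-membered bis(quinolizidin-2-one) stereoisomers.
2. Both piperidone rings and the 16-membered ring ⇐ transannular double Mannich reaction of a bis(iminium), contracting a 24-membered ring (C1–C9a bonds formed last).
3. Bis(iminium) ⇐ dearomatising hydrogenation of a 24-membered bis(N-alkyl-2-pyridone), then lactam hydrosilylation; the pyridone C=O marks the future iminium carbon C9a, so regiochemistry is built in.
4. 24-membered ring ⇐ head-to-tail double aza-Michael cyclodimerisation of one monomer, a 3-alkyl-2-pyridone carrying an isopropenyl ketone.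
5. Monomer ⇐ 3-bromo-2-methoxypyridine + hept-6-enoic acid (B-alkyl Suzuki) + isopropenyl Grignard. Ring order: pyridine (bought) → 24-membered ring → two piperidine rings → two piperidone rings together with the 16-membered ring.

## Route

Step 1
Reactants: 1 hept-6-enoic acid; 2 N,O-dimethylhydroxylamine hydrochloride
Product: 4 N-methoxy-N-methylhept-6-enamide, via hept-6-enoyl imidazolide 3 (not isolated)
Conditions: 1,1'-carbonyldiimidazole, CH2Cl2, 0 → 25 °C; then 2, 25 °C
Reagents that add atoms: N,O-dimethylhydroxylamine hydrochloride (2), CNOC.Cl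
Why: Acyl imidazolide formation followed by aminolysis (Weinreb amide synthesis); no stereocentre is involved.

Step 2
Reactants: 4 N-methoxy-N-methylhept-6-enamide; 5 3-bromo-2-methoxypyridine
Product: 7 N-methoxy-7-(2-methoxypyridin-3-yl)-N-methylheptanamide, via B-alkyl-9-BBN adduct 6 (not isolated)
Conditions: 9-BBN-H (0.5 M in THF), 25 °C; then 5, Pd(dppf)Cl2 (3 mol%), K3PO4, THF/DMF/H2O, 60 °C
Reagents that add atoms: 3-bromo-2-methoxypyridine (5), COc1ncccc1Br
Why: Anti-Markovnikov hydroboration and B-alkyl Suzuki–Miyaura coupling attach the seven-carbon chain to C3 of the pyridine, the Weinreb amide being inert to both; no stereocentre.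

Step 3
Reactants: 7 N-methoxy-7-(2-methoxypyridin-3-yl)-N-methylheptanamide
Product: 8 N-methoxy-N-methyl-7-(2-oxo-1,2-dihydropyridin-3-yl)heptanamide
Conditions: LiCl, TsOH·H2O, DMF, 120 °C
Reagents that add atoms: none
Why: Chloride attacks the methyl group of the N-protonated 2-methoxypyridine (SN2 O-demethylation) and unveils the 2-pyridone, whose carbonyl carbon is the future C9a; no stereocentre.

Step 4
Reactants: 8 N-methoxy-N-methyl-7-(2-oxo-1,2-dihydropyridin-3-yl)heptanamide; 9 isopropenylmagnesium bromide
Product: 10 3-(8-methyl-7-oxonon-8-en-1-yl)pyridin-2(1H)-one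
Conditions: CH2=C(CH3)MgBr (3.2 equiv), THF, −20 → 0 °C; aq. NH4Cl
Reagents that add atoms: isopropenylmagnesium bromide (9), CC(=C)[Mg]Br
Why: Weinreb ketone synthesis, in which the first equivalent of Grignard reagent only deprotonates the pyridone N–H and the chelated tetrahedral adduct stops at the isopropenyl ketone; no stereocentre.

Step 5
Reactants: 10 3-(8-methyl-7-oxonon-8-en-1-yl)pyridin-2(1H)-one (two molecules)
Product: 12 24-membered macrocyclic bis(N-alkyl-2-pyridone) (head-to-tail cyclodimer of 10; CH(CH3) centres unassigned), via open-chain dimer 11 (not isolated)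
Conditions: DBU (0.3 equiv), BHT (trace), MeCN, 5 mM, 60 °C, 10 added by syringe pump
Reagents that add atoms: none
Why: Reversible base-catalysed aza-Michael addition of the pyridone N–H to the isopropenyl ketone gives N-alkylation as the thermodynamic outcome and, under dilution, the strain-free 24-membered cyclodimer (the 12-membered cyclic monomer would be a strained bridged pyridone); the two CH(CH3) centres form unselectively and are re-equilibrated in step 6.

Step 6
Reactants: 12 24-membered macrocyclic bis(N-alkyl-2-pyridone)
Product: 16 racemate of the target (half A 1S,3R,9R,9aR / half B 1S,3R,9S,9aS plus mirror image), via bis-lactam 13 (not isolated), via bis-silyl hemiaminal 14 (not isolated), via bis-iminium 15 (not isolated)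
Conditions: H2 (20 bar), 10% Pd/C, MeOH, 60 °C, filter, evaporate; IrCl(CO)(PPh3)2 (2 mol%), (HMe2Si)2O, PhMe, 25 °C; CF3CO2H, CH2Cl2, 0 → 25 °C, then AcOH, 70 °C; aq. NaHCO3; chromatography on neutral alumina
Reagents that add atoms: none
Why: Heterogeneous hydrogenation dearomatises both pyridones to N-alkyl δ-lactams (hindered dialkyl ketones survive Pd/C), lactam-selective iridium-catalysed hydrosilylation gives the N,O-silyl acetals, and acid ionises them to iminium ions that are trapped by the enol of the ketone on the same nitrogen tether in a six-membered intramolecular Mannich reaction, contracting the 24-membered ring to 16; in warm acid C1/C3 equilibrate by enolisation, C9a by retro-Mannich/Mannich and C9 by iminium–enamine tautomerism, so all eight stereocentres are under thermodynamic control, and the isomer with one trans-fused all-equatorial half and one cis-fused half (each half minimising its own peri and 1,3-diaxial strain) is separated as the racemate while the other diastereomers are returned to the same equilibration.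

Step 7
Reactants: 16 racemate of the target
Product: 17 target, half A (1S,3R,9R,9aR), half B (1S,3R,9S,9aS)
Conditions: preparative SFC, amylose tris(3,5-dimethylphenylcarbamate) phase, CO2/i-PrOH, 30 °C
Reagents that add atoms: none
Why: Chromatographic resolution of the racemate on a chiral stationary phase selects the absolute configuration without making or touching a stereocentre (neutral medium, no enolisation), and the unwanted enantiomer is recycled through the AcOH equilibration of step 6.

## Compound list

1 | hept-6-enoic acid | OC(=O)CCCCC=C | starting material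
2 | N,O-dimethylhydroxylamine hydrochloride | CNOC.Cl | starting material
3 | hept-6-enoyl imidazolide (1-(hept-6-enoyl)-1H-imidazole) | C=CCCCCC(=O)n1ccnc1 | intermediate
4 | N-methoxy-N-methylhept-6-enamide | C=CCCCCC(=O)N(C)OC | intermediate
5 | 3-bromo-2-methoxypyridine | COc1ncccc1Br | starting material
6 | 7-(9-borabicyclo[3.3.1]nonan-9-yl)-N-methoxy-N-methylheptanamide | CON(C)C(=O)CCCCCCB1C2CCCC1CCC2 | intermediate
7 | N-methoxy-7-(2-methoxypyridin-3-yl)-N-methylheptanamide | COc1ncccc1CCCCCCC(=O)N(C)OC | intermediate
8 | N-methoxy-N-methyl-7-(2-oxo-1,2-dihydropyridin-3-yl)heptanamide | CON(C)C(=O)CCCCCCc1ccc[nH]c1=O | intermediate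
9 | isopropenylmagnesium bromide, CH2=C(CH3)MgBr | CC(=C)[Mg]Br | starting material
10 | 3-(8-methyl-7-oxonon-8-en-1-yl)pyridin-2(1H)-one | CC(=C)C(=O)CCCCCCc1ccc[nH]c1=O | intermediate
11 | open-chain dimer: the N–H pyridone of one molecule of 10 added to the enone of a second; one free N–H pyridone and one free isopropenyl ketone remain (CH(CH3) centre racemic) | C=C(C)C(=O)CCCCCCC1=CC=CN(CC(C)C(=O)CCCCCCc2ccc[nH]c2=O)C1=O | intermediate
12 | 24-membered macrocyclic bis(N-alkyl-2-pyridone): each N carries CH2–CH(CH3)–C(=O)–(CH2)6– ending at C3 of the other pyridone (both CH(CH3) diastereomers) | CC1CN2C=CC=C(CCCCCCC(=O)C(C)CN3C=CC=C(CCCCCCC1=O)C3=O)C2=O | intermediate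
13 | 24-membered bis(N-alkylpiperidin-2-one), the hexahydro analogue of 12 at each ring (stereoisomer mixture) | CC1CN2CCCC(CCCCCCC(=O)C(C)CN3CCCC(CCCCCCC1=O)C3=O)C2=O | intermediate
14 | bis(N,O-silyl hemiaminal): each lactam C=O of 13 reduced to CH–O–SiMe2–O–SiMe2H (stereoisomer mixture) | CC1CN2CCCC(CCCCCCC(=O)C(C)CN3CCCC(CCCCCCC1=O)C3O[Si](C)(C)O[SiH](C)C)C2O[Si](C)(C)O[SiH](C)C | intermediate
15 | bis(2,3,4,5-tetrahydropyridinium) bis(trifluoroacetate): each N+=CH carbon is the future C9a (stereoisomer mixture) | CC1C[N+]2=CC(CCCCCCC(=O)C(C)C[N+]3=CC(CCCCCCC1=O)CCC3)CCC2.[O-]C(=O)C(F)(F)F.[O-]C(=O)C(F)(F)F | intermediate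
16 | racemate of the target: 1:1 mixture of 17 and its mirror image | C[C@@H]1CN2CCC[C@H]3CCCCC[C@@H]4C(=O)[C@H](C)CN5CCC[C@H](CCCCC[C@H](C1=O)[C@@H]32)[C@@H]45.C[C@H]1CN2CCC[C@@H]3CCCCC[C@H]4C(=O)[C@@H](C)CN5CCC[C@@H](CCCCC[C@@H](C1=O)[C@H]32)[C@H]45 | intermediate
17 | target: 16-membered macrocyclic bis(3-methylquinolizidin-2-one), C9 of each half joined by (CH2)5 to C1 of the other; half A (1S,3R,9R,9aR), half B (1S,3R,9S,9aS) | C[C@@H]1CN2CCC[C@H]3CCCCC[C@@H]4C(=O)[C@H](C)CN5CCC[C@H](CCCCC[C@H](C1=O)[C@@H]32)[C@@H]45 | target

## Step count and risks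

Total step count: 7 (step 6 is a telescoped three-operation sequence without purification of intermediates).
Longest linear sequence: 7 (fully linear).

**Step 6 (highest risk).** The ketones may be hydrosilylated, ionisation may be incomplete, and the share of 16 in the equilibrium is not known in advance. The fallback forms the C1–C9a bonds before dearomatisation. It sets out from 12. Tf2O with 2,6-di-tert-butyl-4-methylpyridine in CH2Cl2 O-triflates both pyridones to the bis(2-triflyloxypyridinium) bis(triflate) F4. On warming, the ketone enol on each nitrogen tether attacks the activated C2 (addition–elimination, loss of triflate). After NaHCO3 this gives the macrocyclic bis(3,4-dihydro-2H-quinolizin-2-one) F5, already contracted to 16 members. H2 over PtO2 in AcOH then dearomatises both vinylogous-amide pyridine rings to the kinetic, mostly all-cis bis(quinolizidinone) stereoisomer mixture F6. Warming F6 in AcOH at 70 °C equilibrates it, and the fallback comes back to the route at 16.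

**Step 5.** Oligomers or enone polymerisation may dominate over the cyclodimer. The fallback assembles the open-chain dimer stepwise; it sets out from 7 and 10. Compound 7 with CH2=C(CH3)MgBr gives the enone 9-(2-methoxypyridin-3-yl)-2-methylnon-1-en-3-one F1, whose nitrogen is masked as the methyl ether. Slow addition of 10 to excess F1 (5 equiv, DBU, MeCN) gives the 1:1 aza-Michael adduct, the O-methyl-capped open-chain dimer F2, which cannot chain-extend. LiCl/TsOH in DMF cleaves the methyl ether and at the same time converts the enone into its HCl adduct, the β-chloro ketone seco-dimer F3. Cs2CO3 in MeCN at 1 mM eliminates HCl and the liberated enone is closed by a single intramolecular aza-Michael reaction. The fallback comes back to the route at 11 and hence 12.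

**Step 7.** Throughput may be low and α-centres may epimerise on the column. The fallback is a catalyst-controlled deracemisation; it sets out from 16. Hydrogenation uses RuCl2[(S)-binap][(S,S)-dpen] (or its mirror image, chosen by screening) with KOC(CH3)3 in i-PrOH under H2. Under the base, C1 and C3 of both halves epimerise, so 17, its mirror image and the meso isomer interconvert. Both ketone environments of 17 are homochiral (1S,3R), so a catalyst that reads only the local α,α′-configuration should reduce both carbonyls of the wanted enantiomer (a twofold dynamic kinetic resolution) to the all-cis diol F7. NaHCO3-buffered Dess–Martin periodinane then restores both ketones without touching the α-centres, and the fallback comes back to the route at 17.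

Further compounds

F1 | step 5 | 9-(2-methoxypyridin-3-yl)-2-methylnon-1-en-3-one | COc1ncccc1CCCCCCC(=O)C(C)=C
F2 | step 5 | O-methyl-capped open-chain dimer (N-alkylated pyridone of 10 carrying a free isopropenyl ketone and a terminal 2-methoxypyridine) | C=C(C)C(=O)CCCCCCC1=CC=CN(CC(C)C(=O)CCCCCCc2cccnc2OC)C1=O
F3 | step 5 | β-chloro ketone seco-dimer (HCl adduct of 11) | ClCC(C)C(=O)CCCCCCC1=CC=CN(CC(C)C(=O)CCCCCCc2ccc[nH]c2=O)C1=O
F4 | step 6 | 24-membered bis(2-triflyloxypyridinium) bis(triflate) | CC1C[n+]2cccc(CCCCCCC(=O)C(C)C[n+]3cccc(CCCCCCC1=O)c3OS(=O)(=O)C(F)(F)F)c2OS(=O)(=O)C(F)(F)F.[O-]S(=O)(=O)C(F)(F)F.[O-]S(=O)(=O)C(F)(F)F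
F5 | step 6 | 16-membered macrocyclic bis(3-methyl-3,4-dihydro-2H-quinolizin-2-one), C9 of each half joined by (CH2)5 to C1 of the other | CC1CN2C=CC=C(CCCCCC3=C4N(CC(C)C3=O)C=CC=C4CCCCC5)C2=C5C1=O
F6 | step 6 | bis(quinolizidinone) of the target constitution, kinetic all-cis-hydrogenation stereoisomer mixture | CC1CN2CCCC3CCCCCC4C(=O)C(C)CN5CCCC(CCCCCC(C1=O)C32)C45
F7 | step 7 | bis-(2R)-alcohol of the target (both C2 hydroxyls cis to the C1 chain and the C3 methyl) | C[C@@H]1CN2CCC[C@H]3CCCCC[C@@H]4[C@H](O)[C@H](C)CN5CCC[C@H](CCCCC[C@H]([C@@H]1O)[C@@H]32)[C@@H]45
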